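(The readings are calculated for an exercise.)

The easy step comes first: read how fast the starting material goes in the delta run, the earlier flask with half the second substrate of the flask asked about.

| setting | delta | flask |
|---|---|---|
| starting material | 10 mM | 10 mM |
| second substrate | 5.5 mM | 11.0 mM |
| enzyme | 5 µM | 5.0 µM |
| remark | run made earlier |  |
| time |  | 2.5 h |

delta run (percent of the starting material charged)

| time / min | target / % | starting material / % |
|---|---|---|
| 4.00 | 7.3 | 91.6 |
| 8.00 | 12.7 | 82.5 |
| 12.0 | 16.9 | 74.2 |
| 15.0 | 18.7 | 68.4 |
| 20.0 | 21.5 | 59.3 |
| 25.0 | 23.6 | 51.7 |
| 30.0 | 23.2 | 46.7 |

(scatter of a reading: 0.5 percentage points)



- time, not beyond 2.5 h, at which the flask holds most target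
- the amount of target, in percent of the starting material charged, at that time
- the first time at which target reaches 26%, in the same percent

Build the flask one process at a time, and take the main step first, with all lost starting material counted as target. Up to 12.0 min the readings of the delta run show starting material lost at a mean f = 0.0215 /min of the charge. The flask holds more second substrate than starting material, which makes starting material the limiting reagent, so I carry that pace over as an estimate, and at that pace the charge empties in tE = 1/f = 0.775 h.

Now add one loss. Between 20.0 min and 30.0 min the sum of starting material and target in the delta run fell, and that fall per minute, divided by the mean target of the stretch, gives a first-order loss constant k = 0.0488 /min, a value read off the readings and carrying their scatter. On this estimate target climbs as T = (f/k)(1 − exp(−kt)) while the feed lasts. Call the loss constant times the emptying time the race number, x = k·tE = 2.27. The estimated peak falls from the full charge to (1 − exp(−x))/x = 39.5%, and the same curve passes 26% at 0.305 h.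

Last comes the rest. In that late stretch the delta run's pace had sunk to 0.0126 /min, slower than f; that run had less second substrate than the flask, so its slowing is no measure for the flask, but as a judgement of my own I allow for a feed that tails off there too and commit to a peak somewhat below 39.5%, somewhat before 0.775 h.

The forecast, holding that “second substrate never limits”, gives 31% at 0.72 h and reaches the level at 0.4 h. Its peak stands lower than mine.

The flask gives 37.6% at 0.704 h and reaches the level at 0.279 h, and at 0.704 h it still held 10.8% starting material.

    starting material + enzyme ⇌ starting complex (K = 1700 /M, k = 54000 /M/min)
    second substrate + starting complex ⇌ ternary complex (K = 490 /M, k = 25000 /M/s)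
    ternary complex → enzyme + target (k = 65.0 /min)
    starting material + target → side product (k = 2.20 /M/min)
    target ⇌ isomer of the product (K = 2.60, k = 0.0360 /min)
    second substrate + starting complex → spent catalyst (k = 0.570 /M/min)

Now use the race number on a neighbour flask charged with 0.0030 mM of enzyme. If the feed slows in proportion to the enzyme and k is held, x grows to 3.78, and (1 − exp(−x))/x gives 25.9%, while that neighbour flask gave 28.5%.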